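**Strategy.** Numbering: C1 is the ring-fusion carbon with the angular methyl, C4 the isopropyl carbon, C5 the ring-fusion carbinol, C8 the tertiary methyl carbinol, C9 the acyloxy carbon; C2, C3, C6, C7 and C10 are the methylenes between them. In the cycloheptane ring C5, C8 and C9 are oxygenated and C6–C7 is plain, which maps onto a cyclopentane-fused 2-methyl-3-oxidopyrylium (C5–O–C8 as carbonyl ylide, C9–O as oxide) plus a two-carbon alkene. A single (5+2) cycloaddition forms C5–C6 and C7–C8, closes the seven-membered carbocycle with its oxygen bridge and sets C5 against the C4 isopropyl group. The ylide comes from a 6-acetoxypyranone made by Achmatowicz oxidation of an (R)-isopropylcyclopenta[b]furyl carbinol.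

Key step: step 9

Assumption: in step 5 the (S)-configured ligand is taken to deliver hydrogen to the alkene face that gives the (R)-alkane; if a test run shows the opposite sense, the (R)-ligand is used and nothing else changes.

Remark: compounds 7–14 carry cyclopenta[b]furan numbering and 15, 16 and 18 cyclopenta[b]pyran numbering. From 19 onward the skeleton numbering of the first paragraph is used; "daucane" denotes that skeleton.

**Step 1**
Reactants: 1 3-furaldehyde; 2 malonic acid
Product: 4 (E)-3-(furan-3-yl)prop-2-enoic acid, via furylmethylidenemalonic acid 3 (not isolated)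
Conditions: pyridine, piperidine (cat.), 95 °C
Reagents that add atoms: malonic acid (2), OC(=O)CC(=O)O
Why: Knoevenagel–Doebner condensation, in which the piperidine-catalysed condensation product 3 decarboxylates in hot pyridine to the conjugated E-acid; no stereocentre is formed.

**Step 2**
Reactants: 4 (E)-3-(furan-3-yl)prop-2-enoic acid
Product: 5 3-(furan-3-yl)propanoic acid
Conditions: H2 (1 atm), 5% Pd/C, EtOAc, rt, stopped after 1 equiv H2
Reagents that add atoms: none
Why: Catalytic hydrogenation under mild conditions reduces the acrylic C=C bond far faster than the aromatic furan, so uptake is stopped after one equivalent.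

**Step 3**
Reactants: 5 3-(furan-3-yl)propanoic acid
Product: 7 4,5-dihydro-6H-cyclopenta[b]furan-6-one, via 3-(furan-3-yl)propanoyl chloride 6 (not isolated)
Conditions: (COCl)2, DMF (cat.), CH2Cl2, 0 °C to rt; then SnCl4, CH2Cl2, −78 to 0 °C
Reagents that add atoms: none
Why: Intramolecular Friedel–Crafts acylation, in which the acyl chloride tethered to furan C3 can reach only the adjacent α-carbon, the most nucleophilic furan position, with SnCl4 at low temperature as the mild Lewis acid customary for acid-sensitive furans.

**Step 4**
Reactants: 7 4,5-dihydro-6H-cyclopenta[b]furan-6-one; 8 isopropylmagnesium chloride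
Product: 10 6-(propan-2-yl)-4H-cyclopenta[b]furan, via tertiary furylic alcohol 9 (not isolated)
Conditions: i-PrMgCl, CeCl3, THF, −78 to 0 °C; aq. NH4Cl; then p-TsOH (cat.), toluene, rt
Reagents that add atoms: isopropylmagnesium chloride (8), CC(C)[Mg]Cl
Why: Cerium-mediated Grignard 1,2-addition suppresses enolisation of the conjugated cyclopentanone, and the tertiary furylic alcohol 9 then loses water by acid-catalysed E1 elimination to the conjugated endocyclic trisubstituted alkene, as 1-alkylindan-1-ols give 3-alkylindenes.

**Step 5**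
Reactants: 10 6-(propan-2-yl)-4H-cyclopenta[b]furan
Product: 11 (6R)-6-(propan-2-yl)-5,6-dihydro-4H-cyclopenta[b]furan
Conditions: H2 (50 bar), [Ir(cod)(L)][B(C6H3(CF3)2)4] (1 mol%; cod = cycloocta-1,5-diene; L = (S)-4-tert-butyl-2-[2-(diphenylphosphanyl)phenyl]-4,5-dihydrooxazole), CH2Cl2, rt
Reagents that add atoms: none
Why: Asymmetric hydrogenation of an unfunctionalised, aryl-conjugated trisubstituted cyclic alkene with a cationic iridium phosphinooxazoline catalyst, in which the chiral N,P ligand selects the alkene face and so sets the isopropyl-bearing stereocentre (R, the later C4), the only stereocentre of the route set by a reagent.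

**Step 6**
Reactants: 11 (6R)-6-(propan-2-yl)-5,6-dihydro-4H-cyclopenta[b]furan; 12 acetaldehyde
Product: 14 1-[(6R)-6-(propan-2-yl)-5,6-dihydro-4H-cyclopenta[b]furan-2-yl]ethan-1-ol (both carbinol epimers), via 2-furyllithium 13 (not isolated)
Conditions: n-BuLi, THF, −78 to 0 °C; CH3CHO, −78 °C; aq. NH4Cl
Reagents that add atoms: acetaldehyde (12), CC=O
Why: α-Lithiation of the furan at its single free α-position followed by 1,2-addition to the aldehyde; the new carbinol centre forms without control, which is harmless because it becomes the planar C8 of the ylide, and the C6 stereocentre is not acidic enough to be touched.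

**Step 7**
Reactants: 14 1-[(6R)-6-(propan-2-yl)-5,6-dihydro-4H-cyclopenta[b]furan-2-yl]ethan-1-ol
Product: 15 (7R)-7a-hydroxy-2-methyl-7-(propan-2-yl)-5,6,7,7a-tetrahydrocyclopenta[b]pyran-3(2H)-one (epimers at C2 and C7a)
Conditions: NBS, NaHCO3, THF/H2O (4:1), 0 °C
Reagents that add atoms: water, O
Why: Achmatowicz oxidative ring expansion, in which bromonium-induced hydration of the furan and ring opening give a hydroxy enedione that recloses as the six-membered hemiketal; the buffered medium at 0 °C keeps the centre next to the masked ketone from epimerising, and C2 and C7a arise as mixtures.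

**Step 8**
Reactants: 15 (7R)-7a-hydroxy-2-methyl-7-(propan-2-yl)-5,6,7,7a-tetrahydrocyclopenta[b]pyran-3(2H)-one
Product: 16 (7R)-2-methyl-3-oxo-7-(propan-2-yl)-2,3,5,6,7,7a-hexahydrocyclopenta[b]pyran-7a-yl acetate (epimers at C2 and C7a)
Conditions: Ac2O, pyridine, DMAP (cat.), CH2Cl2, 0 °C
Reagents that add atoms: acetic anhydride, CC(=O)OC(C)=O
Why: DMAP-catalysed O-acylation of the tertiary hemiketal hydroxyl, with pyridine as a base too weak to trigger loss of acetic acid, gives the ylide precursor as a mixture of epimers that is used as such.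

**Step 9**
Reactants: 16 (7R)-2-methyl-3-oxo-7-(propan-2-yl)-2,3,5,6,7,7a-hexahydrocyclopenta[b]pyran-7a-yl acetate; 17 (E)-1,2-bis(phenylsulfonyl)ethene
Product: 19 bis-sulfonyl cycloadduct (cyclopentane-fused 8-oxabicyclo[3.2.1]oct-3-en-2-one: enone C9(=O)–C10=C1, oxygen bridge C5–O–C8, methyl on C8, (4R)-isopropyl cis to the C5 oxygen, trans phenylsulfonyl groups on C6 and C7), via oxidopyrylium betaine 18 (not isolated)
Conditions: i-Pr2NEt, 17 (2 equiv), CH2Cl2, rt
Reagents that add atoms: (E)-1,2-bis(phenylsulfonyl)ethene (17), O=S(=O)(/C=C/S(=O)(=O)c1ccccc1)c1ccccc1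
Why: The hindered amine removes the C8 proton while acetate leaves from C5, giving the planar aromatic betaine 18, whose C5–O–C8 unit acts as a carbonyl ylide and adds suprafacially across the electron-poor alkene in a concerted, asynchronous six-electron (5+2) cycloaddition, the established behaviour of 3-oxidopyrylium ylides from acetoxypyranones towards acceptor alkenes. Two rings close in this intermolecular event: the seven-membered carbocycle (C1, C5, C6, C7, C8, C9, C10) by union of the five-carbon ylide chain C5–C1–C10–C9–C8 with the two alkene carbons, and the oxolane O–C5–C6–C7–C8 that makes the product an 8-oxabicyclo[3.2.1]oct-3-en-2-one. C5 and C8 are created together and must be cis because one oxygen bridges them; their absolute sense is set by the C4 stereocentre, whose isopropyl group covers one face of the flat cyclopentane-fused ylide, so that C6 bonds to C5 anti to it and the C5 oxygen ends cis to isopropyl. C6 and C7 are trans because the E geometry of 17 is retained, and their exo or endo sense is irrelevant since both sulfonyl groups are removed in step 11. The only selectivity needed is π-facial: the symmetric disulfone poses no regiochemical question, all epimers of 16 converge on the one ylide, and an excess of a very reactive 2π partner with a non-nucleophilic base at room temperature is chosen so that trapping outruns ylide dimerisation and any proton loss from C4.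

**Step 10**
Reactants: 19 bis-sulfonyl cycloadduct
Product: 21 C1-methyl bis-sulfonyl ketone (C9 ketone, C10 methylene, quaternary C1 with methyl cis to the C5 oxygen and to the C4 isopropyl group, oxygen bridge and sulfonyl groups as in 19), via trimethylsilyl enol ether 20 (not isolated)
Conditions: Me2CuLi (from MeLi and CuI, Et2O, 0 °C), TMSCl, THF, −78 to −40 °C; then 1 M HCl, THF, 0 °C
Reagents that add atoms: lithium dimethylcuprate, [Li+].C[Cu-]C
Why: Chlorotrimethylsilane-accelerated Gilman conjugate addition to the β,β-disubstituted enone, in which methyl enters C1 from the exo face (that of the oxygen bridge) because the two-carbon bridge with its sulfonyl groups shields the other face, so the new quaternary C1 carries methyl cis to the C5 oxygen (cis ring fusion); mild acid then hydrolyses silyl enol ether 20 to the ketone.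

**Step 11**
Reactants: 21 C1-methyl bis-sulfonyl ketone
Product: 22 (1R,4R,5S,8S)-5,8-epoxydauc-6-en-9-one
Conditions: 6% Na(Hg), Na2HPO4, MeOH/THF, −20 °C
Reagents that add atoms: none
Why: Reductive elimination of the vicinal disulfone by sodium amalgam (17 serving as an acetylene equivalent), in which electron transfer expels one benzenesulfinate and the resulting β-sulfonyl carbanion expels the second, a far better leaving group than the bridging alkoxide, to give the C6=C7 alkene while the cold buffered medium leaves the ketone alone.

**Step 12**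
Reactants: 22 (1R,4R,5S,8S)-5,8-epoxydauc-6-en-9-one
Product: 23 (1R,4R,5S,8S)-5,8-epoxydaucan-9-one
Conditions: H2 (1 atm), 10% Pd/C, EtOAc, rt
Reagents that add atoms: none
Why: Catalytic hydrogenation of the strained, unhindered cis-disubstituted C6=C7 bond of the oxabicycle is far faster than reduction of the hindered ketone; no stereocentre is formed.

**Step 13**
Reactants: 23 (1R,4R,5S,8S)-5,8-epoxydaucan-9-one
Product: 25 (1R,4R,5S)-dauc-8-en-5-ol, via hydrazone 24 (not isolated)
Conditions: N2H4·H2O, diethylene glycol, 130 °C; then KOH, 195 °C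
Reagents that add atoms: none
Why: Kishner–Leonard eliminative reduction of an α-alkoxy ketone, in which the anion of hydrazone 24 expels the C8–O bond (held nearly parallel to the C=N π system in the bicycle) and the alkenyl diazene loses N2, so the ether bridge opens to the free C5 tertiary alcohol and the double bond is placed regiospecifically between C8 and C9 without touching C1, C4 or C5.

**Step 14**
Reactants: 25 (1R,4R,5S)-dauc-8-en-5-ol
Product: 26 (1R,4R,5S,8S,9R)-8,9-epoxydaucan-5-ol (epoxide cis to the C5 hydroxyl)
Conditions: VO(acac)2 (5 mol%), t-BuOOH (decane), CH2Cl2, 0 °C to rt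
Reagents that add atoms: tert-butyl hydroperoxide, CC(C)(C)OO
Why: Vanadium-catalysed hydroxyl-directed epoxidation, in which the vanadate ester of the C5 alcohol delivers the peroxide oxygen across the ring to the alkene face syn to it (the geometry in which that oxygen earlier bridged C5 and C8), setting C8 and C9 with the epoxide cis to the C5 hydroxyl; this syn epoxide cannot be opened transannularly by the C5 oxygen, which has no backside access.

**Step 15**
Reactants: 26 (1R,4R,5S,8S,9R)-8,9-epoxydaucan-5-ol
Product: 27 (1R,4R,5S,8R,9R)-daucane-5,8,9-triol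
Conditions: HClO4 (cat.), THF/H2O (3:1), 0 °C
Reagents that add atoms: water, O
Why: Acid-catalysed anti opening of the trisubstituted epoxide by water at the tertiary carbon, which carries most of the positive charge, inverts C8 and leaves C9 untouched, giving the trans-8,9-diol with the C8 hydroxyl anti and the C9 hydroxyl syn to the C5 hydroxyl as the target requires.

**Step 16**
Reactants: 27 (1R,4R,5S,8R,9R)-daucane-5,8,9-triol; 28 4-methoxybenzoyl chloride
Product: 29 (1R,4R,5S,8R,9R)-5,8-dihydroxydaucan-9-yl 4-methoxybenzoate (CNP0244624.1)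
Conditions: pyridine, DMAP (cat.), CH2Cl2, 0 °C to rt
Reagents that add atoms: 4-methoxybenzoyl chloride (28), COc1ccc(C(=O)Cl)cc1
Why: DMAP-catalysed acylation is selective for the only secondary hydroxyl, C9–OH, because the tertiary C5 and C8 hydroxyls are too hindered to react under these conditions; no stereocentre is affected.

**Compound list**

1 | 3-furaldehyde | O=Cc1ccoc1 | starting material
2 | malonic acid | OC(=O)CC(=O)O | starting material
3 | 2-(furan-3-ylmethylidene)propanedioic acid | OC(=O)C(=Cc1ccoc1)C(=O)O | intermediate (not isolated)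
4 | (E)-3-(furan-3-yl)prop-2-enoic acid | OC(=O)/C=C/c1ccoc1 | intermediate
5 | 3-(furan-3-yl)propanoic acid | OC(=O)CCc1ccoc1 | intermediate
6 | 3-(furan-3-yl)propanoyl chloride | ClC(=O)CCc1ccoc1 | intermediate (not isolated)
7 | 4,5-dihydro-6H-cyclopenta[b]furan-6-one | O=C1CCc2ccoc12 | intermediate
8 | isopropylmagnesium chloride | CC(C)[Mg]Cl | starting material
9 | 6-(propan-2-yl)-5,6-dihydro-4H-cyclopenta[b]furan-6-ol (racemic) | CC(C)C1(O)CCc2ccoc12 | intermediate (not isolated)
10 | 6-(propan-2-yl)-4H-cyclopenta[b]furan | CC(C)C1=CCc2ccoc12 | intermediate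
11 | (6R)-6-(propan-2-yl)-5,6-dihydro-4H-cyclopenta[b]furan | CC(C)[C@H]1CCc2ccoc12 | intermediate
12 | acetaldehyde | CC=O | starting material
13 | [(6R)-6-(propan-2-yl)-5,6-dihydro-4H-cyclopenta[b]furan-2-yl]lithium | CC(C)[C@H]1CCc2cc([Li])oc12 | intermediate (not isolated)
14 | 1-[(6R)-6-(propan-2-yl)-5,6-dihydro-4H-cyclopenta[b]furan-2-yl]ethan-1-ol (both carbinol epimers) | CC(C)[C@H]1CCc2cc(C(C)O)oc12 | intermediate
15 | (7R)-7a-hydroxy-2-methyl-7-(propan-2-yl)-5,6,7,7a-tetrahydrocyclopenta[b]pyran-3(2H)-one (epimers at C2 and C7a) | CC1OC2(O)[C@@H](C(C)C)CCC2=CC1=O | intermediate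
16 | (7R)-2-methyl-3-oxo-7-(propan-2-yl)-2,3,5,6,7,7a-hexahydrocyclopenta[b]pyran-7a-yl acetate (epimers at C2 and C7a) | CC1OC2(OC(C)=O)[C@@H](C(C)C)CCC2=CC1=O | intermediate
17 | (E)-1,2-bis(phenylsulfonyl)ethene | O=S(=O)(/C=C/S(=O)(=O)c1ccccc1)c1ccccc1 | starting material
18 | (7R)-2-methyl-7-(propan-2-yl)-6,7-dihydro-5H-cyclopenta[b]pyrylium-3-olate | Cc1[o+]c2[C@@H](C(C)C)CCc2cc1[O-] | intermediate (not isolated)
19 | bis-sulfonyl cycloadduct: enone C9(=O)–C10=C1, oxygen bridge C5–O–C8, C8 methyl, (4R)-isopropyl cis to the C5 oxygen, trans PhSO2 on C6 and C7 (both exo/endo arrangements) | O=C1C=C2CC[C@H](C(C)C)[C@]23O[C@@]1(C)C(S(=O)(=O)c4ccccc4)C3S(=O)(=O)c5ccccc5 | intermediate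
20 | trimethylsilyl enol ether of 21 (C9(OSiMe3)=C10) | C[Si](C)(C)OC1=C[C@@]2(C)CC[C@H](C(C)C)[C@@]23C(S(=O)(=O)c4ccccc4)C(S(=O)(=O)c4ccccc4)[C@]1(C)O3 | intermediate (not isolated)
21 | C1-methyl bis-sulfonyl ketone: 6,7-trans-bis(phenylsulfonyl)-5,8-epoxydaucan-9-one, C1 methyl, C4 isopropyl and oxygen bridge on one face | O=C1C[C@@]2(C)CC[C@H](C(C)C)[C@@]23C(S(=O)(=O)c4ccccc4)C(S(=O)(=O)c4ccccc4)[C@]1(C)O3 | intermediate
22 | (1R,4R,5S,8S)-5,8-epoxydauc-6-en-9-one | O=C1C[C@@]2(C)CC[C@H](C(C)C)[C@@]23C=C[C@]1(C)O3 | intermediate
23 | (1R,4R,5S,8S)-5,8-epoxydaucan-9-one | O=C1C[C@@]2(C)CC[C@H](C(C)C)[C@@]23CC[C@]1(C)O3 | intermediate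
24 | hydrazone of 23 | NN=C1C[C@@]2(C)CC[C@H](C(C)C)[C@@]23CC[C@]1(C)O3 | intermediate (not isolated)
25 | (1R,4R,5S)-dauc-8-en-5-ol | CC1=CC[C@@]2(C)CC[C@H](C(C)C)[C@@]2(O)CC1 | intermediate
26 | (1R,4R,5S,8S,9R)-8,9-epoxydaucan-5-ol | O1[C@@H]2C[C@@]3(C)CC[C@H](C(C)C)[C@@]3(O)CC[C@]12C | intermediate
27 | (1R,4R,5S,8R,9R)-daucane-5,8,9-triol | O[C@@H]1C[C@@]2(C)CC[C@H](C(C)C)[C@@]2(O)CC[C@@]1(C)O | intermediate
28 | 4-methoxybenzoyl chloride | COc1ccc(C(=O)Cl)cc1 | starting material
29 | (1R,4R,5S,8R,9R)-5,8-dihydroxydaucan-9-yl 4-methoxybenzoate | COc1ccc(C(=O)O[C@@H]2C[C@@]3(C)CC[C@H](C(C)C)[C@@]3(O)CC[C@@]2(C)O)cc1 | target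

**Total step count:** 16
**Longest linear sequence:** 16 steps (1 to 29)

**Steps most likely to fail**

1. Step 9 (the (5+2) cycloaddition). Ionisation of the crowded tertiary acetate may be slow. The ylide then stands at a low concentration while the amine removes the C4 proton of 16 (loss of configuration, tautomerisation to an alkylidene pyranone) or attacks the disulfone. Fallback: set out from hemiketal 15 and activate it in the presence of the trap with MsCl, i-Pr2NEt and 17 in CH2Cl2 at −20 °C to rt. The transient hemiketal methanesulfonate F1 carries a far better leaving group and ionises at once at low temperature, so the ylide is formed quickly and captured by 17. The route is rejoined at cycloadduct 19.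

2. Step 10 (conjugate methylation). Methyl transfer to the fully substituted C1 next to quaternary C5 may be slower than deprotonation at C6 or C7 by the organometallic, which would be followed by β-loss of benzenesulfinate. Fallback: remove the sulfonyl groups before the organometallic step. From 19, Luche reduction (NaBH4, CeCl3·7H2O, MeOH, −78 °C) masks the enone as the allylic alcohol F2. Na(Hg), Na2HPO4 in MeOH/THF at −20 °C then gives the diene alcohol F3. Dess–Martin periodinane (NaHCO3, CH2Cl2) restores the enone as the sulfone-free dienone F4. It has no acidic sulfonyl C–H, and the endo face of C1 is still covered by the two-carbon bridge. Me2CuLi with TMSCl, followed by mild acid, then gives 22, where the route is rejoined.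

3. Step 13 (eliminative bridge opening). Protonation of the hydrazone anion at C9 may outrun expulsion of the bridging alkoxide, so that plain Wolff–Kishner deoxygenation keeps the ether bridge. Fallback: from 23, dissolving-metal cleavage of the α-alkoxy ketone (Li, NH3/THF, −78 °C) breaks the C8–O bond and leaves the lithium enolate with its double bond between C8 and C9. After evaporation of ammonia the enolate is trapped in THF with N-(5-chloropyridin-2-yl)bis(trifluoromethanesulfonyl)imide as the enol triflate F5. Reduction with Pd(OAc)2, PPh3, Bu3N and HCO2H in DMF at 60 °C replaces the triflate by hydrogen and gives 25, where the route is rejoined.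

**Further compounds**

F1 | step 9 | (7R)-2-methyl-3-oxo-7-(propan-2-yl)-2,3,5,6,7,7a-hexahydrocyclopenta[b]pyran-7a-yl methanesulfonate (not isolated) | CC1OC2(OS(C)(=O)=O)[C@@H](C(C)C)CCC2=CC1=O
F2 | step 10 | allylic alcohol from 19 (C9 carbinol, C10=C1, sulfonyl groups kept) | OC1C=C2CC[C@H](C(C)C)[C@]23O[C@@]1(C)C(S(=O)(=O)c4ccccc4)C3S(=O)(=O)c5ccccc5
F3 | step 10 | diene alcohol (C9 carbinol, C10=C1 and C6=C7, oxygen bridge C5–O–C8) | OC1C=C2CC[C@H](C(C)C)[C@]23O[C@@]1(C)C=C3
F4 | step 10 | sulfone-free dienone (C9 ketone, C10=C1 and C6=C7, oxygen bridge C5–O–C8) | O=C1C=C2CC[C@H](C(C)C)[C@]23O[C@@]1(C)C=C3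
F5 | step 13 | (1R,4R,5S)-5-hydroxydauc-8-en-9-yl trifluoromethanesulfonate | CC1=C(OS(=O)(=O)C(F)(F)F)C[C@@]2(C)CC[C@H](C(C)C)[C@@]2(O)CC1
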